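**Plan**

- The target is a depside of two 2,4-dihydroxy-6-(2-oxoheptyl)benzoic acid units. It has no stereocentre and no configured double bond, so no stereocontrol is needed.
- The retrosynthesis cuts the two pentyl–C(=O) bonds first (back to two N-methoxy-N-methylamides). It then cuts the ring A bonds C1–C(=O) and C6–CH2 together, then the malonyl C(=O)–O bond to the ring B phenol, and last the ring B CH2–C(=O)N bond.
- The enabling feature is that ring A carries the ester carbonyl on C1 and the side-chain CH2 on the adjacent C6, just as carbonyl and CH2 are adjacent in a malonyl unit. C2, on the other side of C1, bears an oxygen, so a 3,5-dioxygenated benzyne slipped between the malonyl CH2 and its aryl ester carbonyl gives ring A in the right orientation.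
- In the forward direction no ring is built. Ring B is elaborated from orsellinic acid and ring A arrives as the aryne made from 3,5-bis(benzyloxy)phenol. Both pentyl groups are then added in one operation, and one hydrogenolysis removes all four benzyl groups.

Key step: step 11

Remark: the ring B ketone is carried as a second N-methoxy-N-methylamide and every hydroxyl and the acid as benzyl derivatives, so that no acid is needed after the depside ester exists. Orsellinic acid, 3,5-bis(benzyloxy)phenol and Meldrum's acid are taken as purchased.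

**Route**

Step 1
Reactants: 1 3,5-bis(benzyloxy)phenol
Product: 2 2-bromo-3,5-bis(benzyloxy)phenol
Conditions: NBS (1.0 equiv), i-Pr2NH (0.1 equiv), CH2Cl2, −78 °C to 0 °C
Reagents that add atoms: N-bromosuccinimide (O=C1CCC(=O)N1Br)
Why: Amine-mediated electrophilic bromination of a phenol delivers bromine ortho to the hydroxyl; the two ortho sites are equivalent and the para site is screened by two benzyloxy groups, any para isomer being removable by chromatography.

Step 2
Reactants: 2 2-bromo-3,5-bis(benzyloxy)phenol
Product: 3 [2-bromo-3,5-bis(benzyloxy)phenoxy]trimethylsilane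
Conditions: HMDS (1.5 equiv), THF, 70 °C; volatiles removed in vacuo
Reagents that add atoms: hexamethyldisilazane (C[Si](C)(C)N[Si](C)(C)C)
Why: O-silylation of a phenol with hexamethyldisilazane needs no base and gives only ammonia beside the silyl ether required for the silyl shift of step 3.

Step 3
Reactants: 3 [2-bromo-3,5-bis(benzyloxy)phenoxy]trimethylsilane
Product: 5 3,5-bis(benzyloxy)-2-(trimethylsilyl)phenyl trifluoromethanesulfonate, via lithium 3,5-bis(benzyloxy)-2-(trimethylsilyl)phenoxide 4 (not isolated)
Conditions: n-BuLi (1.1 equiv), THF, −100 °C; then Tf2O (1.25 equiv), −100 °C to −80 °C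
Reagents that add atoms: trifluoromethanesulfonic anhydride (O=S(=O)(OS(=O)(=O)C(F)(F)F)C(F)(F)F)
Why: Bromine–lithium exchange is faster than any deprotonation at this temperature and triggers the 1,3 oxygen-to-carbon silyl shift (retro-Brook rearrangement); the resulting lithium phenoxide is O-triflated in the same flask, the standard way to ortho-silylaryl triflates.

Step 4
Reactants: 6 2,2-dimethyl-1,3-dioxane-4,6-dione (Meldrum's acid)
Product: 7 3-[methoxy(methyl)amino]-3-oxopropanoic acid
Conditions: MeNH(OMe)·HCl (1.0 equiv), Et3N (1.05 equiv), MeCN, 70 °C; aqueous HCl work-up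
Reagents that add atoms: N,O-dimethylhydroxylamine hydrochloride (CNOC.Cl)
Why: Aminolysis of Meldrum's acid opens the ring acylal with loss of acetone and stops at the malonic half-amide because the carboxylate formed is no longer electrophilic.

Step 5
Reactants: 8 2,4-dihydroxy-6-methylbenzoic acid (orsellinic acid)
Product: 9 benzyl 2,4-dihydroxy-6-methylbenzoate
Conditions: BnBr (1.05 equiv), KHCO3 (1.1 equiv), DMF, 23 °C
Reagents that add atoms: benzyl bromide (BrCc1ccccc1)
Why: Hydrogen carbonate deprotonates only the carboxylic acid, so SN2 O-alkylation of the carboxylate gives the benzyl ester and leaves both phenols free, at a temperature that avoids decarboxylation.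

Step 6
Reactants: 9 benzyl 2,4-dihydroxy-6-methylbenzoate
Product: 10 benzyl 2-hydroxy-4-(methoxymethoxy)-6-methylbenzoate
Conditions: MOMCl (1.05 equiv), i-Pr2NEt (1.5 equiv), CH2Cl2, 0 °C
Reagents that add atoms: chloromethyl methyl ether (COCCl)
Why: Williamson-type alkylation occurs selectively at the 4-hydroxyl because the 2-hydroxyl is tied to the ester carbonyl by an intramolecular hydrogen bond and is far less nucleophilic.

Step 7
Reactants: 10 benzyl 2-hydroxy-4-(methoxymethoxy)-6-methylbenzoate
Product: 11 benzyl 2-(benzyloxy)-4-(methoxymethoxy)-6-methylbenzoate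
Conditions: BnBr (1.3 equiv), K2CO3 (2 equiv), DMF, 60 °C
Reagents that add atoms: benzyl bromide (BrCc1ccccc1)
Why: Williamson ether synthesis under more forcing conditions alkylates the chelated phenol, and the methoxymethyl ether and benzyl ester are stable to carbonate.

Step 8
Reactants: 11 benzyl 2-(benzyloxy)-4-(methoxymethoxy)-6-methylbenzoate
Product: 13 benzyl 2-(benzyloxy)-6-{2-[methoxy(methyl)amino]-2-oxoethyl}-4-(methoxymethoxy)benzoate, via lithiated toluate 12 (not isolated)
Conditions: LiN(i-Pr)2 (LDA, 2.1 equiv), THF, −78 °C; then ClC(O)N(OMe)Me (1.05 equiv), −78 °C to −40 °C; AcOH quench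
Reagents that add atoms: N-methoxy-N-methylcarbamoyl chloride (CON(C)C(Cl)=O)
Why: Lateral lithiation of an ortho-toluate gives the ester-stabilised benzylic anion, which is C-acylated by the carbamoyl chloride; the second equivalent of base takes up the more acidic CH2 of the product so that it does not quench unreacted anion.

Step 9
Reactants: 13 benzyl 2-(benzyloxy)-6-{2-[methoxy(methyl)amino]-2-oxoethyl}-4-(methoxymethoxy)benzoate
Product: 14 benzyl 2-(benzyloxy)-4-hydroxy-6-{2-[methoxy(methyl)amino]-2-oxoethyl}benzoate
Conditions: HCl (cat.), MeOH/THF, 40 °C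
Reagents that add atoms: none
Why: Acid-catalysed acetal exchange with methanol removes the methoxymethyl group, while the benzyl ether, the hindered benzyl ester and the amide are inert to dilute acid.

Step 10
Reactants: 14 benzyl 2-(benzyloxy)-4-hydroxy-6-{2-[methoxy(methyl)amino]-2-oxoethyl}benzoate; 7 3-[methoxy(methyl)amino]-3-oxopropanoic acid
Product: 15 benzyl 2-(benzyloxy)-6-{2-[methoxy(methyl)amino]-2-oxoethyl}-4-({3-[methoxy(methyl)amino]-3-oxopropanoyl}oxy)benzoate
Conditions: DCC (1.2 equiv), DMAP (0.1 equiv), CH2Cl2, 0 °C to 23 °C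
Reagents that add atoms: none
Why: Steglich esterification joins the unhindered malonic half-acid to the only free phenol, and an intermediate carbamoyl ketene, if formed, is trapped by the phenol to the same ester.

Step 11
Reactants: 15 benzyl 2-(benzyloxy)-6-{2-[methoxy(methyl)amino]-2-oxoethyl}-4-({3-[methoxy(methyl)amino]-3-oxopropanoyl}oxy)benzoate; 5 3,5-bis(benzyloxy)-2-(trimethylsilyl)phenyl trifluoromethanesulfonate
Product: 17 benzyl 4-{[2,4-bis(benzyloxy)-6-{2-[methoxy(methyl)amino]-2-oxoethyl}benzoyl]oxy}-2-(benzyloxy)-6-{2-[methoxy(methyl)amino]-2-oxoethyl}benzoate, via 3,5-bis(benzyloxy)benzyne 16 (not isolated)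
Conditions: CsF (3 equiv), anhydrous MeCN, 40 °C; 5 (1.5 equiv) added slowly
Reagents that add atoms: none
Why: Proposed new method: fluoride removes the silyl group of 5 and triflate departs to give aryne 16 while CsF (later the product enolate) deprotonates the doubly activated CH2 of 15; the carbanion adds to the aryne carbon meta to the flanking benzyloxy group, the aryl anion formed beside that oxygen attacks the neighbouring aryl ester carbonyl (4-exo-trig) to a benzocyclobutenoxide, and this fragments by C–C cleavage to the amide enolate, which is protonated by further 15. The closest known reactions are the aryne acyl-alkylation of beta-keto esters and the aryne insertion into the C–C bond of dialkyl malonates; a malonyl unit with one aryl ester and one N-methoxy-N-methylamide has not been used in this way. No ring remains in the product, the four-membered ring being transient, and no stereocentre is created. Three selectivities are needed: the site of carbanion addition, secured by the inductive pull of the flanking C–O bond on the developing aryl anion as is general for 3-alkoxyarynes; acyl transfer from the aryl ester and not the amide, which follows from the much higher electrophilicity of an aryl ester (if the alkoxide expels the ring B phenoxide instead, that phenoxide reopens the benzocyclobutenone to the same product); and acyl transfer ahead of protonation of the aryl anion, favoured because the transfer is intramolecular and the medium aprotic. The low temperature and slow addition of 5 are meant to keep the malonyl enolate from shedding the ring B phenoxide as a ketene before it meets the aryne.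

Step 12
Reactants: 17 benzyl 4-{[2,4-bis(benzyloxy)-6-{2-[methoxy(methyl)amino]-2-oxoethyl}benzoyl]oxy}-2-(benzyloxy)-6-{2-[methoxy(methyl)amino]-2-oxoethyl}benzoate
Product: 18 benzyl 4-{[2,4-bis(benzyloxy)-6-(2-oxoheptyl)benzoyl]oxy}-2-(benzyloxy)-6-(2-oxoheptyl)benzoate
Conditions: n-C5H11MgBr (3.5 equiv), CeCl3 (3.5 equiv, anhydrous), THF, −78 °C; 1 M HCl work-up at 0 °C
Reagents that add atoms: pentylmagnesium bromide (CCCCC[Mg]Br)
Why: Weinreb ketone synthesis on both amides: the weakly basic organocerium reagent adds instead of enolising the benzylic amides, the chelated tetrahedral intermediates prevent over-addition, and both esters are 2,6-disubstituted benzoates too shielded to react at this temperature.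

Step 13
Reactants: 18 benzyl 4-{[2,4-bis(benzyloxy)-6-(2-oxoheptyl)benzoyl]oxy}-2-(benzyloxy)-6-(2-oxoheptyl)benzoate
Product: 19 4-{[2,4-dihydroxy-6-(2-oxoheptyl)benzoyl]oxy}-2-hydroxy-6-(2-oxoheptyl)benzoic acid (CNP0165432.0)
Conditions: H2 (1 atm), 10% Pd/C, EtOAc/THF, 23 °C
Reagents that add atoms: none
Why: Catalytic hydrogenolysis cleaves the three benzyl ethers and the benzyl ester under neutral conditions that leave the aliphatic ketones and the aryl ester untouched, the classical last step of depside syntheses.

**Compound list**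

1 | 3,5-bis(benzyloxy)phenol | Oc1cc(OCc2ccccc2)cc(OCc2ccccc2)c1 | starting material
2 | 2-bromo-3,5-bis(benzyloxy)phenol | Oc1cc(OCc2ccccc2)cc(OCc2ccccc2)c1Br | intermediate
3 | [2-bromo-3,5-bis(benzyloxy)phenoxy]trimethylsilane | C[Si](C)(C)Oc1cc(OCc2ccccc2)cc(OCc2ccccc2)c1Br | intermediate
4 | lithium 3,5-bis(benzyloxy)-2-(trimethylsilyl)phenoxide | [Li+].[O-]c1cc(OCc2ccccc2)cc(OCc2ccccc2)c1[Si](C)(C)C | intermediate
5 | 3,5-bis(benzyloxy)-2-(trimethylsilyl)phenyl trifluoromethanesulfonate | C[Si](C)(C)c1c(OS(=O)(=O)C(F)(F)F)cc(OCc2ccccc2)cc1OCc1ccccc1 | intermediate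
6 | 2,2-dimethyl-1,3-dioxane-4,6-dione (Meldrum's acid) | CC1(C)OC(=O)CC(=O)O1 | starting material
7 | 3-[methoxy(methyl)amino]-3-oxopropanoic acid | CON(C)C(=O)CC(=O)O | intermediate
8 | 2,4-dihydroxy-6-methylbenzoic acid (orsellinic acid) | Cc1cc(O)cc(O)c1C(=O)O | starting material
9 | benzyl 2,4-dihydroxy-6-methylbenzoate | Cc1cc(O)cc(O)c1C(=O)OCc1ccccc1 | intermediate
10 | benzyl 2-hydroxy-4-(methoxymethoxy)-6-methylbenzoate | COCOc1cc(C)c(C(=O)OCc2ccccc2)c(O)c1 | intermediate
11 | benzyl 2-(benzyloxy)-4-(methoxymethoxy)-6-methylbenzoate | COCOc1cc(C)c(C(=O)OCc2ccccc2)c(OCc2ccccc2)c1 | intermediate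
12 | benzyl 2-(benzyloxy)-6-(lithiomethyl)-4-(methoxymethoxy)benzoate (ester-stabilised benzylic anion) | [Li]Cc1cc(OCOC)cc(OCc2ccccc2)c1C(=O)OCc1ccccc1 | intermediate
13 | benzyl 2-(benzyloxy)-6-{2-[methoxy(methyl)amino]-2-oxoethyl}-4-(methoxymethoxy)benzoate | COCOc1cc(CC(=O)N(C)OC)c(C(=O)OCc2ccccc2)c(OCc2ccccc2)c1 | intermediate
14 | benzyl 2-(benzyloxy)-4-hydroxy-6-{2-[methoxy(methyl)amino]-2-oxoethyl}benzoate | CON(C)C(=O)Cc1cc(O)cc(OCc2ccccc2)c1C(=O)OCc1ccccc1 | intermediate
15 | benzyl 2-(benzyloxy)-6-{2-[methoxy(methyl)amino]-2-oxoethyl}-4-({3-[methoxy(methyl)amino]-3-oxopropanoyl}oxy)benzoate | CON(C)C(=O)CC(=O)Oc1cc(CC(=O)N(C)OC)c(C(=O)OCc2ccccc2)c(OCc2ccccc2)c1 | intermediate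
16 | 3,5-bis(benzyloxy)benzyne | C1#CC(OCc2ccccc2)=CC(OCc2ccccc2)=C1 | intermediate
17 | benzyl 4-{[2,4-bis(benzyloxy)-6-{2-[methoxy(methyl)amino]-2-oxoethyl}benzoyl]oxy}-2-(benzyloxy)-6-{2-[methoxy(methyl)amino]-2-oxoethyl}benzoate | CON(C)C(=O)Cc1cc(OC(=O)c2c(OCc3ccccc3)cc(OCc3ccccc3)cc2CC(=O)N(C)OC)cc(OCc2ccccc2)c1C(=O)OCc1ccccc1 | intermediate
18 | benzyl 4-{[2,4-bis(benzyloxy)-6-(2-oxoheptyl)benzoyl]oxy}-2-(benzyloxy)-6-(2-oxoheptyl)benzoate | CCCCCC(=O)Cc1cc(OC(=O)c2c(OCc3ccccc3)cc(OCc3ccccc3)cc2CC(=O)CCCCC)cc(OCc2ccccc2)c1C(=O)OCc1ccccc1 | intermediate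
19 | 4-{[2,4-dihydroxy-6-(2-oxoheptyl)benzoyl]oxy}-2-hydroxy-6-(2-oxoheptyl)benzoic acid | CCCCCC(=O)Cc1cc(OC(=O)c2c(O)cc(O)cc2CC(=O)CCCCC)cc(O)c1C(=O)O | target

**Step count**

Total steps: 13. Longest linear sequence: 9 steps (steps 5 to 13, from orsellinic acid 8).

**Steps most likely to fail, with fallbacks**

Step 11. The malonyl enolate of 15 may lose the ring B phenoxide as a ketene faster than it meets the aryne, so that the phenoxide O-arylates instead. The aryl anion may also be protonated before acyl transfer, or fluoride may cleave the activated aryl ester. The fallback makes the ring A–CH2 and ring A–carbonyl bonds by the established aryne insertion into a dialkyl malonate and the depside ester by classical acylation. It sets out from 5 and 14 and returns at 17.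
- Aryne 16 is released from 5 (CsF, MeCN) in the presence of commercial tert-butyl methyl malonate. Transfer of the less hindered methyl ester carbonyl should give methyl 2,4-bis(benzyloxy)-6-(2-tert-butoxy-2-oxoethyl)benzoate F1.
- The hindered methyl ester is cleaved by SN2 demethylation with lithium propane-1-thiolate (LiSPr) in HMPA at 23 °C, which spares the tert-butyl ester, to give 2,4-bis(benzyloxy)-6-(2-tert-butoxy-2-oxoethyl)benzoic acid F2.
- This acid is esterified with phenol 14 (DCC, DMAP, CH2Cl2) to benzyl 4-{[2,4-bis(benzyloxy)-6-(2-tert-butoxy-2-oxoethyl)benzoyl]oxy}-2-(benzyloxy)-6-{2-[methoxy(methyl)amino]-2-oxoethyl}benzoate F3. An ester side chain is chosen here because an amide oxygen would cyclise onto the activated acid.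
- TFA in CH2Cl2 at 0 °C removes the tert-butyl group to give {3,5-bis(benzyloxy)-2-[(3-(benzyloxy)-4-(benzyloxycarbonyl)-5-{2-[methoxy(methyl)amino]-2-oxoethyl}phenoxy)carbonyl]phenyl}acetic acid F4.
- Coupling of this acid with N,O-dimethylhydroxylamine hydrochloride (EDC·HCl, HOBt, i-Pr2NEt) returns to 17.

Step 12. The organometallic may enolise the benzylic amides instead of adding. The ring A enolate or the tetrahedral adduct may then attack the neighbouring aryl ester through oxygen, with loss of the ring B phenol and enol-lactone formation, and prolonged exposure may attack the esters. The fallback uses a far less basic sp-carbon nucleophile and leaves the saturation of the chain to the final hydrogenation. It sets out from 17 and returns at 19.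
- Lithium pent-1-ynide (LiC≡CPr, THF, −78 °C) adds to both N-methoxy-N-methylamides to give benzyl 4-{[2,4-bis(benzyloxy)-6-(2-oxohept-3-yn-1-yl)benzoyl]oxy}-2-(benzyloxy)-6-(2-oxohept-3-yn-1-yl)benzoate F5.
- H2 over Pd/C in EtOAc then saturates both triple bonds and removes the four benzyl groups in one operation, giving 19 directly.

Step 8. The benzylic anion may be quenched by proton transfer from the product, the carbamoyl chloride may be consumed by the amide base, or a second acylation may occur, so conversion to the mono-amide may stall. The fallback separates C–C and C–N bond formation. It sets out from 11 and returns at 13.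
- The lithiated toluate 12 is generated as before and quenched with CO2 gas at −78 °C. The carboxylate formed cannot be acylated again, and acidic work-up gives [3-(benzyloxy)-2-(benzyloxycarbonyl)-5-(methoxymethoxy)phenyl]acetic acid F6.
- This acid is condensed with N,O-dimethylhydroxylamine hydrochloride (EDC·HCl, HOBt, i-Pr2NEt, CH2Cl2) to give 13.

**Further compounds**

F1 | step 11 | methyl 2,4-bis(benzyloxy)-6-(2-tert-butoxy-2-oxoethyl)benzoate | COC(=O)c1c(OCc2ccccc2)cc(OCc2ccccc2)cc1CC(=O)OC(C)(C)C
F2 | step 11 | 2,4-bis(benzyloxy)-6-(2-tert-butoxy-2-oxoethyl)benzoic acid | OC(=O)c1c(OCc2ccccc2)cc(OCc2ccccc2)cc1CC(=O)OC(C)(C)C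
F3 | step 11 | benzyl 4-{[2,4-bis(benzyloxy)-6-(2-tert-butoxy-2-oxoethyl)benzoyl]oxy}-2-(benzyloxy)-6-{2-[methoxy(methyl)amino]-2-oxoethyl}benzoate | CON(C)C(=O)Cc1cc(OC(=O)c2c(OCc3ccccc3)cc(OCc3ccccc3)cc2CC(=O)OC(C)(C)C)cc(OCc2ccccc2)c1C(=O)OCc1ccccc1
F4 | step 11 | {3,5-bis(benzyloxy)-2-[(3-(benzyloxy)-4-(benzyloxycarbonyl)-5-{2-[methoxy(methyl)amino]-2-oxoethyl}phenoxy)carbonyl]phenyl}acetic acid | CON(C)C(=O)Cc1cc(OC(=O)c2c(OCc3ccccc3)cc(OCc3ccccc3)cc2CC(=O)O)cc(OCc2ccccc2)c1C(=O)OCc1ccccc1
F5 | step 12 | benzyl 4-{[2,4-bis(benzyloxy)-6-(2-oxohept-3-yn-1-yl)benzoyl]oxy}-2-(benzyloxy)-6-(2-oxohept-3-yn-1-yl)benzoate | CCCC#CC(=O)Cc1cc(OC(=O)c2c(OCc3ccccc3)cc(OCc3ccccc3)cc2CC(=O)C#CCCC)cc(OCc2ccccc2)c1C(=O)OCc1ccccc1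
F6 | step 8 | [3-(benzyloxy)-2-(benzyloxycarbonyl)-5-(methoxymethoxy)phenyl]acetic acid | COCOc1cc(CC(=O)O)c(C(=O)OCc2ccccc2)c(OCc2ccccc2)c1
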